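The oxolane (O1, C2, C3, C4, C5) is disconnected at C2–C3. The feature used is the C2–H bond: it is flanked by O1 and an electron-rich guaiacyl ring and stands 1,5 to C3. A rhodium carbenoid generated at C3 inserts into that bond, which in one operation forms C2–C3, closes the ring and sets C2 and C3 relative to C4. The precursor is an open-chain tert-butyl α-diazo ester in which C4 carries the silylated vanillyl ether arm (C5–O1–C2H2Ar) and the silylated carbinol Cα. Both its stereocentres come from one anti aldol. The tert-butyl ester is chosen because a methyl ester would lactonise at both γ-hydroxy ester stages.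

Key step: step 10

Labels: the oxolane numbering of the target (O1, C2–C5; Cα = carbinol carbon on C4) is used for all intermediates. TBS = tert-butyldimethylsilyl. ArS = 4-(TBSO)-3-methoxyphenyl.

Assumption: in the MgCl2-catalysed anti aldol the aldehyde is taken to add to the face of the chelated Z-enolate remote from the auxiliary benzyl group (the facial sense of imide enolate alkylation), so the (R)-auxiliary leads to the (3S,4R) adduct.

Step 1
Reactants: 1 vanillin
Product: 2 4-(TBSO)-3-methoxybenzaldehyde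
Conditions: TBSCl, imidazole, DMF, 0 °C → rt
Reagents that add atoms: tert-butyldimethylsilyl chloride, CC(C)(C)[Si](C)(C)Cl
Why: Imidazole-promoted O-silylation of the acidic phenol is fast and leaves the aldehyde alone (silyl ether protection).

Step 2
Reactants: 2 4-(TBSO)-3-methoxybenzaldehyde
Product: 3 [4-(TBSO)-3-methoxyphenyl]methanol
Conditions: NaBH4, MeOH, 0 °C
Reagents that add atoms: none
Why: Borohydride reduction of the aldehyde is chemoselective and the aryl silyl ether survives brief contact with cold methanol (carbonyl hydride reduction), which avoids having to distinguish the phenol from the benzylic alcohol of vanillyl alcohol.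

Step 3
Reactants: 3 [4-(TBSO)-3-methoxyphenyl]methanol
Product: 4 4-(TBSO)-3-methoxybenzyl 2,2,2-trichloroacetimidate
Conditions: Cl3CCN, DBU (10 mol %), CH2Cl2, 0 °C; used without storage
Reagents that add atoms: trichloroacetonitrile, N#CC(Cl)(Cl)Cl
Why: Base-catalysed addition of the benzylic alkoxide to the electron-poor nitrile should proceed as it does for 4-methoxybenzyl alcohol (trichloroacetimidate formation).

Step 4
Reactants: 5 (R)-4-benzyl-1,3-oxazolidin-2-one; 6 4-tert-butoxy-4-oxobutanoic acid
Product: 8 tert-butyl 4-[(4R)-4-benzyl-2-oxo-1,3-oxazolidin-3-yl]-4-oxobutanoate, via mixed pivalic anhydride 7 (not isolated)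
Conditions: 6, PivCl, Et3N, THF, −20 °C; then LiCl, 5, −20 °C → rt
Reagents that add atoms: none
Why: The LiCl-activated oxazolidinone attacks the less hindered carbonyl of the mixed anhydride, so no strong base meets the tert-butyl ester (N-acylation of a chiral auxiliary through a mixed anhydride).

Step 5
Reactants: 8 tert-butyl 4-[(4R)-4-benzyl-2-oxo-1,3-oxazolidin-3-yl]-4-oxobutanoate; 2 4-(TBSO)-3-methoxybenzaldehyde
Product: 10 anti aldol tert-butyl (3S,4R)-3-{[(4R)-4-benzyl-2-oxo-1,3-oxazolidin-3-yl]carbonyl}-4-ArS-4-hydroxybutanoate, via trimethylsilyl ether 9 (not isolated)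
Conditions: MgCl2 (20 mol %), Et3N, TMSCl, EtOAc, 23 °C; then PPTS (cat.), MeOH, 0 °C
Reagents that add atoms: none
Why: Soft enolisation by MgCl2/Et3N gives the chelated Z-enolate of the imide only, which should add to the non-enolisable, electron-rich aldehyde on the face away from the benzyl group through a boat-like closed transition state and so set C4 and Cα in the anti sense, while TMSCl traps the aldolate, blocks reversal and turns the metal over (magnesium-halide-catalysed direct anti aldol of an N-acyloxazolidinone); the mild methanolysis then frees a carbinol that the hindered tert-butyl ester does not acylate.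

Step 6
Reactants: 10 anti aldol adduct
Product: 11 tert-butyl (3S,4R)-3-{[(4R)-4-benzyl-2-oxo-1,3-oxazolidin-3-yl]carbonyl}-4-ArS-4-(TBSO)butanoate
Conditions: TBSOTf, 2,6-lutidine, CH2Cl2, −78 → 0 °C
Reagents that add atoms: tert-butyldimethylsilyl triflate, CC(C)(C)[Si](C)(C)OS(=O)(=O)C(F)(F)F
Why: The silyl triflate caps the hindered benzylic alcohol at low temperature under a non-nucleophilic base, so retro-aldol, epimerisation at C4 and loss of the tert-butyl ester are not expected (silyl ether protection).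

Step 7
Reactants: 11 silylated aldol imide
Product: 12 tert-butyl (3R,4R)-4-ArS-4-(TBSO)-3-(hydroxymethyl)butanoate
Conditions: LiBH4, MeOH (1 equiv), Et2O, 0 °C; used promptly
Reagents that add atoms: none
Why: Hydride attacks the activated exocyclic imide carbonyl far faster than the tert-butyl ester, and that ester is too hindered to lactonise with the new C5 hydroxyl in the cold (reductive removal of the auxiliary, which is recovered).

Step 8
Reactants: 12 primary alcohol; 4 4-(TBSO)-3-methoxybenzyl trichloroacetimidate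
Product: 13 tert-butyl (3R,4R)-4-ArS-4-(TBSO)-3-{[(4-(TBSO)-3-methoxybenzyl)oxy]methyl}butanoate
Conditions: PPTS (10 mol %), CH2Cl2, 0 °C → rt
Reagents that add atoms: none
Why: Protonation of the imidate releases a benzylic cation stabilised by the para-silyloxy group, which the primary alcohol captures, and the weakly acidic, base-free medium avoids silyl migration from Cα–O to C5–O, lactonisation and ionisation at Cα (acid-catalysed trichloroacetimidate benzylation).

Step 9
Reactants: 13 vanillyl ether ester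
Product: 15 tert-butyl (3R,4R)-2-diazo-4-ArS-4-(TBSO)-3-{[(4-(TBSO)-3-methoxybenzyl)oxy]methyl}butanoate, via 2-trifluoroacetyl ester 14 (not isolated)
Conditions: LDA [LiN(iPr)2], THF, −78 °C; CF3CO2CH2CF3, −78 °C; aq NH4Cl; then p-ABSA, Et3N, MeCN, rt
Reagents that add atoms: 4-acetamidobenzenesulfonyl azide, CC(=O)Nc1ccc(cc1)S(=O)(=O)N=[N+]=[N-]
Why: The ester enolate is C-acylated by the trifluoroacetate, and the activated methine then takes the diazo group from the sulfonyl azide while the trifluoroacetyl group leaves as the N-sulfonyl amide (deacylative Regitz diazo transfer); no leaving group sits β to the enolate carbon, so C4 and both ether arms stay intact.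

Step 10
Reactants: 15 α-diazo ester
Product: 16 all-trans tert-butyl (2R,3R,4R)-2-ArS-4-[(R)-ArS(TBSO)methyl]oxolane-3-carboxylate
Conditions: Rh2(OPiv)4 [Rh2(O2CCMe3)4] (1 mol %), 4 Å MS, CH2Cl2 (5 mM), slow addition of 15 at −78 °C, then → −20 °C
Reagents that add atoms: none
Why: The catalyst binds the diazo carbon, N2 departs, and a benzylic C–H σ bond of the vanillyl ether attacks the empty carbenoid orbital at C3 in one asynchronous three-centre step in which hydrogen runs ahead of carbon, with retention at C2. The closest known reaction type is the dirhodium-carboxylate cyclisation of 4-alkoxy-2-diazoalkanoates to oxolane-3-carboxylates by insertion next to the ether oxygen. The oxolane closes as a 1,5 insertion, with C3, C4, C5, O1 and C2 becoming the ring. C2 is controlled by C4, because with the large C4 side chain and the C2 aryl group both pseudo-equatorial only the pro-R hydrogen is presented, which gives the 2,4-cis (2R) centre; C3 is fixed with the tert-butyl ester pseudo-equatorial and trans to both neighbours, and since this is also the most stable epimer, DBU would correct any leakage. The step needs chemoselectivity over the 1,2-hydride shift from C4, over five-membered closure onto the guaiacyl ring on Cα and over the tert-butyl C–H bonds; the target bond is the only one activated by both oxygen and a para-silyloxy arene, C4–H is made less hydridic by its two β-oxygen substituents, and a bulky, electron-rich carboxylate in the cold favours insertion over hydride shift and arene attack. An achiral catalyst is chosen deliberately, since the phthalimido amino acid carboxylates favour 2,3-cis products, which here would oppose the bias of C4.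

Step 11
Reactants: 16 all-trans oxolane ester
Product: 17 {(2R,3S,4R)-2-ArS-4-[(R)-ArS(TBSO)methyl]oxolan-3-yl}methanol
Conditions: LiAlH4, THF, 0 °C; then H2O, aq NaOH
Reagents that add atoms: none
Why: LiAlH4 reduces even the hindered tert-butyl ester to the primary alcohol while ethers and silyl ethers persist in the cold, and hydride addition outruns deprotonation so C3 is kept (ester reduction).

Step 12
Reactants: 17 tris-silylated triol
Product: 18 target (2R,3S,4R)-2-(4-hydroxy-3-methoxyphenyl)-4-[(R)-hydroxy(4-hydroxy-3-methoxyphenyl)methyl]-3-(hydroxymethyl)oxolane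
Conditions: TBAF, AcOH (1:1), THF, 0 °C → rt
Reagents that add atoms: none
Why: Fluoride cleaves the two aryl silyl ethers and the benzylic one, and the acetic acid buffer keeps the phenols protonated, so quinone methide formation and epimerisation at C2 or Cα should not set in (fluoride desilylation).

Compound list
1 | vanillin | COc1cc(C=O)ccc1O | starting material
2 | 4-(TBSO)-3-methoxybenzaldehyde | COc1cc(C=O)ccc1O[Si](C)(C)C(C)(C)C | intermediate
3 | [4-(TBSO)-3-methoxyphenyl]methanol | COc1cc(CO)ccc1O[Si](C)(C)C(C)(C)C | intermediate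
4 | 4-(TBSO)-3-methoxybenzyl 2,2,2-trichloroacetimidate | COc1cc(COC(=N)C(Cl)(Cl)Cl)ccc1O[Si](C)(C)C(C)(C)C | intermediate
5 | (R)-4-benzyl-1,3-oxazolidin-2-one | O=C1N[C@H](Cc2ccccc2)CO1 | starting material
6 | 4-tert-butoxy-4-oxobutanoic acid (mono-tert-butyl succinate) | CC(C)(C)OC(=O)CCC(=O)O | starting material
7 | 4-tert-butoxy-4-oxobutanoic pivalic anhydride | CC(C)(C)OC(=O)CCC(=O)OC(=O)C(C)(C)C | intermediate
8 | tert-butyl 4-[(4R)-4-benzyl-2-oxo-1,3-oxazolidin-3-yl]-4-oxobutanoate | CC(C)(C)OC(=O)CCC(=O)N1[C@H](Cc2ccccc2)COC1=O | intermediate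
9 | tert-butyl (3S,4R)-3-{[(4R)-4-benzyl-2-oxo-1,3-oxazolidin-3-yl]carbonyl}-4-ArS-4-(trimethylsilyloxy)butanoate | COc1cc([C@H](O[Si](C)(C)C)[C@@H](C(=O)N2[C@H](Cc3ccccc3)COC2=O)CC(=O)OC(C)(C)C)ccc1O[Si](C)(C)C(C)(C)C | intermediate
10 | tert-butyl (3S,4R)-3-{[(4R)-4-benzyl-2-oxo-1,3-oxazolidin-3-yl]carbonyl}-4-ArS-4-hydroxybutanoate | COc1cc([C@H](O)[C@@H](C(=O)N2[C@H](Cc3ccccc3)COC2=O)CC(=O)OC(C)(C)C)ccc1O[Si](C)(C)C(C)(C)C | intermediate
11 | tert-butyl (3S,4R)-3-{[(4R)-4-benzyl-2-oxo-1,3-oxazolidin-3-yl]carbonyl}-4-ArS-4-(TBSO)butanoate | COc1cc([C@H](O[Si](C)(C)C(C)(C)C)[C@@H](C(=O)N2[C@H](Cc3ccccc3)COC2=O)CC(=O)OC(C)(C)C)ccc1O[Si](C)(C)C(C)(C)C | intermediate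
12 | tert-butyl (3R,4R)-4-ArS-4-(TBSO)-3-(hydroxymethyl)butanoate | COc1cc([C@H](O[Si](C)(C)C(C)(C)C)[C@@H](CO)CC(=O)OC(C)(C)C)ccc1O[Si](C)(C)C(C)(C)C | intermediate
13 | tert-butyl (3R,4R)-4-ArS-4-(TBSO)-3-{[(4-(TBSO)-3-methoxybenzyl)oxy]methyl}butanoate | COc1cc([C@H](O[Si](C)(C)C(C)(C)C)[C@@H](COCc2ccc(O[Si](C)(C)C(C)(C)C)c(OC)c2)CC(=O)OC(C)(C)C)ccc1O[Si](C)(C)C(C)(C)C | intermediate
14 | 2-(trifluoroacetyl) derivative of 13 (C3 epimers) | COc1cc([C@H](O[Si](C)(C)C(C)(C)C)[C@@H](COCc2ccc(O[Si](C)(C)C(C)(C)C)c(OC)c2)C(C(=O)C(F)(F)F)C(=O)OC(C)(C)C)ccc1O[Si](C)(C)C(C)(C)C | intermediate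
15 | tert-butyl (3R,4R)-2-diazo-4-ArS-4-(TBSO)-3-{[(4-(TBSO)-3-methoxybenzyl)oxy]methyl}butanoate | COc1cc([C@H](O[Si](C)(C)C(C)(C)C)[C@@H](COCc2ccc(O[Si](C)(C)C(C)(C)C)c(OC)c2)C(=[N+]=[N-])C(=O)OC(C)(C)C)ccc1O[Si](C)(C)C(C)(C)C | intermediate
16 | tert-butyl (2R,3R,4R)-2-ArS-4-[(R)-ArS(TBSO)methyl]oxolane-3-carboxylate (all-trans) | COc1cc([C@H](O[Si](C)(C)C(C)(C)C)[C@H]2CO[C@@H](c3ccc(O[Si](C)(C)C(C)(C)C)c(OC)c3)[C@@H]2C(=O)OC(C)(C)C)ccc1O[Si](C)(C)C(C)(C)C | intermediate
17 | {(2R,3S,4R)-2-ArS-4-[(R)-ArS(TBSO)methyl]oxolan-3-yl}methanol | COc1cc([C@H](O[Si](C)(C)C(C)(C)C)[C@H]2CO[C@@H](c3ccc(O[Si](C)(C)C(C)(C)C)c(OC)c3)[C@@H]2CO)ccc1O[Si](C)(C)C(C)(C)C | intermediate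
18 | (2R,3S,4R)-2-(4-hydroxy-3-methoxyphenyl)-4-[(R)-hydroxy(4-hydroxy-3-methoxyphenyl)methyl]-3-(hydroxymethyl)oxolane | COc1cc([C@H](O)[C@H]2CO[C@@H](c3ccc(O)c(OC)c3)[C@@H]2CO)ccc1O | target

Total steps: 12. Longest linear sequence: 9 steps (steps 4–12, or equally step 1 followed by steps 5–12).

Steps most likely to fail

**Step 10 (C–H insertion).**
- What may go wrong: the carbenoid may be consumed by hydride migration from C4, or by electrophilic attack on the guaiacyl ring on Cα, before it reaches C2–H. The choice between the two diastereotopic benzylic hydrogens may also be weak.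
- Leakage at C3 alone is harmless, because DBU in toluene converts the all-cis ester into 16.
- The fallback sets out from 12 (with 2 as the aryl source) and returns at 16. It makes the same C2–C3 bond by polar chemistry, with C2 at the acyl oxidation level.
- Pinnick oxidation of 2 (NaClO2, NaH2PO4, 2-methyl-2-butene) gives 4-(TBSO)-3-methoxybenzoic acid F1. Steglich esterification with 12 (EDC, DMAP, CH2Cl2) gives the C5 aroate ester F2.
- LDA [LiN(iPr)2] (2.2 equiv, THF, −78 °C) triggers an intramolecular Claisen-type O-to-C aroyl shift through a five-membered tetrahedral intermediate, giving the hydroxy β-keto ester F3.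
- PPTS in warm toluene cyclodehydrates F3 to the 2-aryl-4,5-dihydrofuran-3-carboxylate F4.
- Hydrogenation (H2, Pd/C, EtOAc) from the face opposite the C4 side chain should give the all-cis oxolane ester F5, which already has the 2,4-cis relationship. DBU then epimerises C3 to give 16.

**Step 9 (diazo transfer).**
- What may go wrong: trifluoroacetylation of the hindered, β-branched enolate may be incomplete or may take place on oxygen, so that the azide finds no activated methine.
- The fallback sets out from 13 and returns at 15. It brings in the nitrogen one atom at a time.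
- Enolisation with KN(SiMe3)2 (THF, −78 °C), 2,4,6-triisopropylbenzenesulfonyl azide and an acetic acid quench give the α-azido ester F6, whose C3 configuration is irrelevant.
- Staudinger reduction (PPh3, THF/H2O) gives the α-amino ester F7.
- Diazotisation with isoamyl nitrite and catalytic AcOH in warm CHCl3 gives 15.

**Step 5 (anti aldol).**
- What may go wrong: the remote ester carbonyl may compete for magnesium, eroding the anti and facial selectivity or slowing turnover.
- The fallback sets out from 2 and returns at 12. It replaces auxiliary control by enamine catalysis.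
- Commercial tert-butyl 4-oxobutanoate is added slowly to 2 and L-proline (DMF, 4 °C). The acid-directed enamine aldol should give the anti hydroxy aldehyde tert-butyl (3S,4R)-3-formyl-4-ArS-4-hydroxybutanoate F8.
- TBSOTf/2,6-lutidine gives the silyl ether aldehyde F9, and NaBH4 in cold MeOH gives 12. This route also makes steps 4, 6 and 7 unnecessary.

Further compounds
F1 | step 10 | 4-(TBSO)-3-methoxybenzoic acid | COc1cc(C(=O)O)ccc1O[Si](C)(C)C(C)(C)C
F2 | step 10 | tert-butyl (3R,4R)-4-ArS-4-(TBSO)-3-{[(4-(TBSO)-3-methoxybenzoyl)oxy]methyl}butanoate | COc1cc([C@H](O[Si](C)(C)C(C)(C)C)[C@@H](COC(=O)c2ccc(O[Si](C)(C)C(C)(C)C)c(OC)c2)CC(=O)OC(C)(C)C)ccc1O[Si](C)(C)C(C)(C)C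
F3 | step 10 | tert-butyl (3R,4R)-2-[4-(TBSO)-3-methoxybenzoyl]-4-ArS-4-(TBSO)-3-(hydroxymethyl)butanoate (C2 epimers of the butanoate) | COc1cc([C@H](O[Si](C)(C)C(C)(C)C)[C@@H](CO)C(C(=O)c2ccc(O[Si](C)(C)C(C)(C)C)c(OC)c2)C(=O)OC(C)(C)C)ccc1O[Si](C)(C)C(C)(C)C
F4 | step 10 | tert-butyl (4R)-2-ArS-4-[(R)-ArS(TBSO)methyl]-4,5-dihydrofuran-3-carboxylate | COc1cc([C@H](O[Si](C)(C)C(C)(C)C)[C@H]2COC(c3ccc(O[Si](C)(C)C(C)(C)C)c(OC)c3)=C2C(=O)OC(C)(C)C)ccc1O[Si](C)(C)C(C)(C)C
F5 | step 10 | tert-butyl (2R,3S,4R)-2-ArS-4-[(R)-ArS(TBSO)methyl]oxolane-3-carboxylate (all-cis) | COc1cc([C@H](O[Si](C)(C)C(C)(C)C)[C@H]2CO[C@@H](c3ccc(O[Si](C)(C)C(C)(C)C)c(OC)c3)[C@H]2C(=O)OC(C)(C)C)ccc1O[Si](C)(C)C(C)(C)C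
F6 | step 9 | 2-azido derivative of 13 (C3 epimers) | COc1cc([C@H](O[Si](C)(C)C(C)(C)C)[C@@H](COCc2ccc(O[Si](C)(C)C(C)(C)C)c(OC)c2)C(N=[N+]=[N-])C(=O)OC(C)(C)C)ccc1O[Si](C)(C)C(C)(C)C
F7 | step 9 | 2-amino derivative of 13 (C3 epimers) | COc1cc([C@H](O[Si](C)(C)C(C)(C)C)[C@@H](COCc2ccc(O[Si](C)(C)C(C)(C)C)c(OC)c2)C(N)C(=O)OC(C)(C)C)ccc1O[Si](C)(C)C(C)(C)C
F8 | step 5 | tert-butyl (3S,4R)-3-formyl-4-ArS-4-hydroxybutanoate | COc1cc([C@H](O)[C@@H](C=O)CC(=O)OC(C)(C)C)ccc1O[Si](C)(C)C(C)(C)C
F9 | step 5 | tert-butyl (3S,4R)-3-formyl-4-ArS-4-(TBSO)butanoate | COc1cc([C@H](O[Si](C)(C)C(C)(C)C)[C@@H](C=O)CC(=O)OC(C)(C)C)ccc1O[Si](C)(C)C(C)(C)C
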